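**Retrosynthetic overview**
- Target ⇐ C8 lithiation and acylation with a Weinreb cinnamamide, then desilylation, of a 5,7-dioxygenated flavan that lacks the chalcone arm.
- Flavan (ring C, closed second) ⇐ acid-triggered ring switch of an all-cis 2,4,6-trisubstituted tetrahydropyran: the benzylic C–O bond ionises and a ring A phenol recloses.
- Key disconnection: ring A aryl–C4 bond ⇐ iron-catalysed radical cross-coupling of a 4-bromotetrahydropyran with a 2,6-bis(MOM-oxy)aryl Grignard; capture of the ring radical sets C4.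
- Bromotetrahydropyran (ring formed first) ⇐ Prins cyclisation of an (R)-homoallylic alcohol (Heck, then Ir-catalysed allylation) with 4-silyloxybenzaldehyde.
- Ring A ⇐ resorcinol bis-MOM ether by C–H borylation, oxidation and methylation; all three hydroxyphenyl rings ⇐ one silyl-protected 4-iodophenol.

Abbreviations: TIPS = triisopropylsilyl, TIPSO = TIPS-oxy, MOM = methoxymethyl.
Assumption: triisopropyl(4-iodophenoxy)silane and 1,3-bis(methoxymethoxy)benzene are bought as such (protected 4-iodophenol and resorcinol).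

**Step 1**
Reactants: 1 triisopropyl(4-iodophenoxy)silane; 2 allyl alcohol
Product: 3 aldehyde 3-[4-(TIPSO)phenyl]propanal
Conditions: Pd(OAc)2 (3 mol%), Bu4NCl, NaHCO3, DMF, 45 °C
Reagents that add atoms: none
Why: Jeffery-type Heck reaction in which the arylpalladium species adds to the terminal carbon of allyl alcohol and β-hydride elimination toward the carbinol releases an enol that tautomerises to the aldehyde; no stereocenter is formed.

**Step 2**
Reactants: 3 aldehyde 3-[4-(TIPSO)phenyl]propanal; 4 allyl acetate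
Product: 5 (3R)-1-[4-(TIPSO)phenyl]hex-5-en-3-ol
Conditions: [Ir(cod)Cl]2 (2.5 mol%), (S)-Cl,MeO-BIPHEP (5 mol%), 4-chloro-3-nitrobenzoic acid (10 mol%), Cs2CO3 (20 mol%), i-PrOH (2 equiv), THF, 100 °C
Reagents that add atoms: none
Why: Krische iridium-catalysed transfer-hydrogenative carbonyl allylation, in which the chiral cyclometalated allyliridium species adds to one face of the aldehyde through a closed chair transition state and so sets the R carbinol that becomes the side-chain alcohol of the target (ligand antipode chosen for R; the sense should be confirmed on the first batch).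

**Step 3**
Reactants: 1 triisopropyl(4-iodophenoxy)silane
Product: 7 para-substituted aldehyde 4-(TIPSO)benzaldehyde, via arylmagnesium chloride 6 (not isolated)
Conditions: i-PrMgCl·LiCl, THF, 0 °C to rt; DMF; aq. NH4Cl
Reagents that add atoms: N,N-dimethylformamide, CN(C)C=O
Why: Iodine–magnesium exchange followed by Bouveault formylation, with the para silyl ether inert to the Grignard reagent; no stereocenter is formed.

**Step 4**
Reactants: 5 (3R)-1-[4-(TIPSO)phenyl]hex-5-en-3-ol; 7 4-(TIPSO)benzaldehyde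
Product: 8 (2R,4S,6R)-4-bromo-2-[4-(TIPSO)phenyl]-6-{2-[4-(TIPSO)phenyl]ethyl}oxane (all-cis)
Conditions: Me3SiBr (1.3 equiv), InBr3 (10 mol%), CH2Cl2, −78 °C to 0 °C
Reagents that add atoms: bromotrimethylsilane, C[Si](C)(C)Br
Why: Prins cyclisation in which the oxocarbenium ion closes through a chair with both substituents equatorial and bromide captures the ring cation equatorially, so the single carbinol stereocenter of 5 dictates the all-cis pattern and the absolute configuration at C2 and C4 (C4 is reset in step 6 and C2 in step 7).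

**Step 5**
Reactants: 9 1,3-bis(methoxymethoxy)benzene
Product: 12 1-methoxy-3,5-bis(methoxymethoxy)benzene, via arylboronate 10 (not isolated), via sodium phenoxide 11 (not isolated)
Conditions: HBpin (1.5 equiv), [Ir(OMe)(cod)]2 (1.5 mol%), dtbpy (3 mol%), THF, 80 °C; then NaOH, H2O2, 0 °C; then Me2SO4, rt
Reagents that add atoms: hydrogen peroxide, OO; dimethyl sulfate, COS(=O)(=O)OC
Why: Sterically governed iridium-catalysed C–H borylation occurs only at the one position not ortho to a substituent, and boronate oxidation followed by Williamson methylation of the phenoxide turns the C–B bond into the methoxy group; no stereocenter is formed.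

**Step 6**
Reactants: 12 1-methoxy-3,5-bis(methoxymethoxy)benzene; 8 all-cis bromooxane
Product: 15 (2R,4S,6R)-4-[4-methoxy-2,6-bis(methoxymethoxy)phenyl]-2-[4-(TIPSO)phenyl]-6-{2-[4-(TIPSO)phenyl]ethyl}oxane (all-cis), via aryllithium 13 (not isolated), via arylmagnesium bromide 14 (not isolated)
Conditions: n-BuLi, THF, 0 °C; MgBr2·OEt2; then added over 1 h to 8, FeCl3 (5 mol%), TMEDA (1.5 equiv), THF, 0 °C to rt
Reagents that add atoms: none
Why: Directed ortho-metalation between the two MOM ethers and transmetalation to magnesium feed an iron-catalysed Kumada-type cross-coupling that runs through the secondary oxan-4-yl radical, and this planar radical, held in a chair by the two equatorial substituents, is captured by the bulky aryliron species from the equatorial side, so the aryl group ends cis to both neighbours whatever the bromide configuration and the future chroman C4 is fixed as S.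

**Step 7**
Reactants: 15 all-cis 4-aryloxane
Product: 17 (2R)-1-{(2R,4S)-5-hydroxy-7-methoxy-2-[4-(TIPSO)phenyl]-3,4-dihydro-2H-chromen-4-yl}-4-[4-(TIPSO)phenyl]butan-2-ol, via bisphenol 16 (not isolated)
Conditions: HCl (2 M), MeOH–THF, 40 °C; evaporate; BF3·OEt2 (0.3 equiv), CH2Cl2, −20 °C to 0 °C
Reagents that add atoms: none
Why: Acidic methanolysis of the MOM acetals is followed by Lewis-acid ionisation of the benzylic C2–O bond of the oxane (SN1 opening to a para-silyloxybenzyl cation) and capture by one of the two equivalent ring A phenols, and because this closure is reversible C2 settles with the aryl group equatorial and the C4 side chain pseudo-axial away from the C5 oxygen, giving the 2,4-trans (2R,4S) chroman while C4 and the carbinol carbon are untouched.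

**Step 8**
Reactants: 17 chroman diol
Product: 18 (2R,4R)-7-methoxy-5-(TIPSO)-2-[4-(TIPSO)phenyl]-4-{(2R)-2-(TIPSO)-4-[4-(TIPSO)phenyl]butyl}-3,4-dihydro-2H-chromene (same spatial arrangement as 17; the C4 descriptor changes only through CIP ranking)
Conditions: TIPSOTf (2.5 equiv), 2,6-lutidine, CH2Cl2, 0 °C to rt
Reagents that add atoms: triisopropylsilyl triflate, CC(C)[Si](OS(=O)(=O)C(F)(F)F)(C(C)C)C(C)C
Why: Silyl ether formation at the phenol and the secondary alcohol, where the bulky non-coordinating silyl ether on the C5 oxygen later shields C6 from lithiation; no stereocenter is affected.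

**Step 9**
Reactants: 1 triisopropyl(4-iodophenoxy)silane; 19 N-methoxy-N-methylacrylamide
Product: 20 (2E)-N-methoxy-N-methyl-3-[4-(TIPSO)phenyl]prop-2-enamide
Conditions: Pd(OAc)2 (2 mol%), P(o-tol)3 (4 mol%), Et3N, MeCN, 80 °C
Reagents that add atoms: none
Why: Mizoroki–Heck reaction in which syn insertion and syn β-hydride elimination give the E alkene; no stereocenter is formed.

**Step 10**
Reactants: 18 tetrasilylated chroman; 20 Weinreb cinnamamide
Product: 23 target (2E)-1-{(2R,4S)-5-hydroxy-4-[(2R)-2-hydroxy-4-(4-hydroxyphenyl)butyl]-2-(4-hydroxyphenyl)-7-methoxy-3,4-dihydro-2H-chromen-8-yl}-3-(4-hydroxyphenyl)prop-2-en-1-one, via aryllithium 21 (not isolated), via silylated chalcone 22 (not isolated)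
Conditions: n-BuLi (1.2 equiv), THF, 0 °C; 20, −78 °C to 0 °C; AcOH (8 equiv); then TBAF (8 equiv), rt to 40 °C
Reagents that add atoms: none
Why: Directed ortho-metalation at C8 (between the methoxy group and the ring oxygen, C6 being shielded by the silyl ether) and Weinreb ketone synthesis by 1,2-addition to the cinnamamide are followed in the same pot by buffered fluoride desilylation of all five silyl ethers; no stereocenter is formed or touched and the E alkene is kept.

**Compound list**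
1 | triisopropyl(4-iodophenoxy)silane | CC(C)[Si](Oc1ccc(I)cc1)(C(C)C)C(C)C | starting material
2 | allyl alcohol | C=CCO | starting material
3 | 3-[4-(TIPSO)phenyl]propanal | O=CCCc1ccc(O[Si](C(C)C)(C(C)C)C(C)C)cc1 | intermediate
4 | allyl acetate | CC(=O)OCC=C | starting material
5 | (3R)-1-[4-(TIPSO)phenyl]hex-5-en-3-ol | C=CC[C@H](O)CCc1ccc(O[Si](C(C)C)(C(C)C)C(C)C)cc1 | intermediate
6 | [4-(TIPSO)phenyl]magnesium chloride | Cl[Mg]c1ccc(O[Si](C(C)C)(C(C)C)C(C)C)cc1 | intermediate (not isolated)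
7 | 4-(TIPSO)benzaldehyde | O=Cc1ccc(O[Si](C(C)C)(C(C)C)C(C)C)cc1 | intermediate
8 | (2R,4S,6R)-4-bromo-2-[4-(TIPSO)phenyl]-6-{2-[4-(TIPSO)phenyl]ethyl}oxane | Br[C@@H]1C[C@H](c2ccc(O[Si](C(C)C)(C(C)C)C(C)C)cc2)O[C@H](CCc2ccc(O[Si](C(C)C)(C(C)C)C(C)C)cc2)C1 | intermediate
9 | 1,3-bis(methoxymethoxy)benzene | COCOc1cccc(OCOC)c1 | starting material
10 | 2-[3,5-bis(methoxymethoxy)phenyl]-4,4,5,5-tetramethyl-1,3,2-dioxaborolane | COCOc1cc(OCOC)cc(B2OC(C)(C)C(C)(C)O2)c1 | intermediate (not isolated)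
11 | sodium 3,5-bis(methoxymethoxy)phenoxide | [Na+].[O-]c1cc(OCOC)cc(OCOC)c1 | intermediate (not isolated)
12 | 1-methoxy-3,5-bis(methoxymethoxy)benzene | COCOc1cc(OC)cc(OCOC)c1 | intermediate
13 | [4-methoxy-2,6-bis(methoxymethoxy)phenyl]lithium | COCOc1cc(OC)cc(OCOC)c1[Li] | intermediate (not isolated)
14 | [4-methoxy-2,6-bis(methoxymethoxy)phenyl]magnesium bromide | COCOc1cc(OC)cc(OCOC)c1[Mg]Br | intermediate (not isolated)
15 | (2R,4S,6R)-4-[4-methoxy-2,6-bis(methoxymethoxy)phenyl]-2-[4-(TIPSO)phenyl]-6-{2-[4-(TIPSO)phenyl]ethyl}oxane | COCOc1cc(OC)cc(OCOC)c1[C@@H]1C[C@H](c2ccc(O[Si](C(C)C)(C(C)C)C(C)C)cc2)O[C@H](CCc2ccc(O[Si](C(C)C)(C(C)C)C(C)C)cc2)C1 | intermediate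
16 | 5-methoxy-2-{(2R,4S,6R)-2-[4-(TIPSO)phenyl]-6-{2-[4-(TIPSO)phenyl]ethyl}oxan-4-yl}benzene-1,3-diol | COc1cc(O)c([C@@H]2C[C@H](c3ccc(O[Si](C(C)C)(C(C)C)C(C)C)cc3)O[C@H](CCc3ccc(O[Si](C(C)C)(C(C)C)C(C)C)cc3)C2)c(O)c1 | intermediate (not isolated)
17 | (2R)-1-{(2R,4S)-5-hydroxy-7-methoxy-2-[4-(TIPSO)phenyl]-3,4-dihydro-2H-chromen-4-yl}-4-[4-(TIPSO)phenyl]butan-2-ol | COc1cc(O)c2c(c1)O[C@@H](c1ccc(O[Si](C(C)C)(C(C)C)C(C)C)cc1)C[C@@H]2C[C@H](O)CCc1ccc(O[Si](C(C)C)(C(C)C)C(C)C)cc1 | intermediate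
18 | (2R,4R)-7-methoxy-5-(TIPSO)-2-[4-(TIPSO)phenyl]-4-{(2R)-2-(TIPSO)-4-[4-(TIPSO)phenyl]butyl}-3,4-dihydro-2H-chromene | COc1cc(O[Si](C(C)C)(C(C)C)C(C)C)c2c(c1)O[C@@H](c1ccc(O[Si](C(C)C)(C(C)C)C(C)C)cc1)C[C@@H]2C[C@H](O[Si](C(C)C)(C(C)C)C(C)C)CCc1ccc(O[Si](C(C)C)(C(C)C)C(C)C)cc1 | intermediate
19 | N-methoxy-N-methylacrylamide | C=CC(=O)N(C)OC | starting material
20 | (2E)-N-methoxy-N-methyl-3-[4-(TIPSO)phenyl]prop-2-enamide | CON(C)C(=O)/C=C/c1ccc(O[Si](C(C)C)(C(C)C)C(C)C)cc1 | intermediate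
21 | 8-lithio derivative of 18 | COc1cc(O[Si](C(C)C)(C(C)C)C(C)C)c2c(c1[Li])O[C@@H](c1ccc(O[Si](C(C)C)(C(C)C)C(C)C)cc1)C[C@@H]2C[C@H](O[Si](C(C)C)(C(C)C)C(C)C)CCc1ccc(O[Si](C(C)C)(C(C)C)C(C)C)cc1 | intermediate (not isolated)
22 | (2E)-1-[(2R,4R)-7-methoxy-5-(TIPSO)-2-[4-(TIPSO)phenyl]-4-{(2R)-2-(TIPSO)-4-[4-(TIPSO)phenyl]butyl}-3,4-dihydro-2H-chromen-8-yl]-3-[4-(TIPSO)phenyl]prop-2-en-1-one | COc1cc(O[Si](C(C)C)(C(C)C)C(C)C)c2c(c1C(=O)/C=C/c1ccc(O[Si](C(C)C)(C(C)C)C(C)C)cc1)O[C@@H](c1ccc(O[Si](C(C)C)(C(C)C)C(C)C)cc1)C[C@@H]2C[C@H](O[Si](C(C)C)(C(C)C)C(C)C)CCc1ccc(O[Si](C(C)C)(C(C)C)C(C)C)cc1 | intermediate (not isolated)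
23 | (2E)-1-{(2R,4S)-5-hydroxy-4-[(2R)-2-hydroxy-4-(4-hydroxyphenyl)butyl]-2-(4-hydroxyphenyl)-7-methoxy-3,4-dihydro-2H-chromen-8-yl}-3-(4-hydroxyphenyl)prop-2-en-1-one | COc1cc(O)c2c(c1C(=O)/C=C/c1ccc(O)cc1)O[C@@H](c1ccc(O)cc1)C[C@@H]2C[C@H](O)CCc1ccc(O)cc1 | target

**Totals**
Total step count: 10. Longest linear sequence: 7 steps (1 → 2 → 4 → 6 → 7 → 8 → 10).

**Steps most likely to fail**

Step 6. A di-ortho-oxygenated aryl Grignard may transfer slowly to iron, so that β-hydride elimination or reduction of the ring radical wins, or the cis selectivity may be lower than expected. The fallback builds the same bond by polar chemistry. It sets out from 5 and 7: a Prins cyclisation in CF3CO2H/CH2Cl2 gives the all-cis oxan-4-yl trifluoroacetate F1, and aq. NaHCO3/MeOH gives the all-cis oxan-4-ol F2. Dess–Martin oxidation gives the oxan-4-one F3, and aryllithium 13 adds to it to give the tertiary benzylic alcohol F4. Ionic hydrogenation (Et3SiH, BF3·OEt2, CH2Cl2, −78 °C), with axial hydride delivery to the benzylic cation, places the aryl group equatorial and comes back to the route at 15.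

Step 7. Ionisation of the benzylic ether may be sluggish with only a silyloxy donor, or intermolecular Friedel–Crafts alkylation and a C2 epimer mixture may compete. The fallback uses a quinone-methide relay with the free phenol. It sets out from 15: TBAF removes the two aryl silyl ethers to give the MOM-protected bisphenol F5. Dilute HCl in MeOH (25–40 °C) then removes the MOM groups, and the free para-hydroxyphenyl group lets the oxane open through a neutral para-quinone methide that a ring A phenol recloses to the tetrahydroxy chroman F6. Exhaustive silylation (TIPSOTf, 2,6-lutidine) comes back to the route at 18.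

Step 10. Lithiation may stray to C6 or to the benzylic C2–H, or the hindered aryllithium may add poorly to the amide. The fallback functionalises C8 electrophilically. It sets out from 18: NBS (CH2Cl2, −78 °C) brominates C8, para to the C5 oxygen, to give the 8-bromochroman F7. Bromine–lithium exchange (t-BuLi, THF, −78 °C) comes back to the route at aryllithium 21.

**Further compounds**
F1 | step 6 | (2R,4S,6R)-2-[4-(TIPSO)phenyl]-6-{2-[4-(TIPSO)phenyl]ethyl}oxan-4-yl trifluoroacetate | FC(F)(F)C(=O)O[C@@H]1C[C@H](c2ccc(O[Si](C(C)C)(C(C)C)C(C)C)cc2)O[C@H](CCc2ccc(O[Si](C(C)C)(C(C)C)C(C)C)cc2)C1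
F2 | step 6 | (2R,4S,6R)-2-[4-(TIPSO)phenyl]-6-{2-[4-(TIPSO)phenyl]ethyl}oxan-4-ol | O[C@@H]1C[C@H](c2ccc(O[Si](C(C)C)(C(C)C)C(C)C)cc2)O[C@H](CCc2ccc(O[Si](C(C)C)(C(C)C)C(C)C)cc2)C1
F3 | step 6 | (2R,6R)-2-[4-(TIPSO)phenyl]-6-{2-[4-(TIPSO)phenyl]ethyl}oxan-4-one | O=C1C[C@H](c2ccc(O[Si](C(C)C)(C(C)C)C(C)C)cc2)O[C@H](CCc2ccc(O[Si](C(C)C)(C(C)C)C(C)C)cc2)C1
F4 | step 6 | (2R,6R)-4-[4-methoxy-2,6-bis(methoxymethoxy)phenyl]-2-[4-(TIPSO)phenyl]-6-{2-[4-(TIPSO)phenyl]ethyl}oxan-4-ol (either C4 epimer) | COCOc1cc(OC)cc(OCOC)c1C1(O)C[C@H](c2ccc(O[Si](C(C)C)(C(C)C)C(C)C)cc2)O[C@H](CCc2ccc(O[Si](C(C)C)(C(C)C)C(C)C)cc2)C1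
F5 | step 7 | 4-{(2R,4S,6R)-6-[2-(4-hydroxyphenyl)ethyl]-4-[4-methoxy-2,6-bis(methoxymethoxy)phenyl]oxan-2-yl}phenol | COCOc1cc(OC)cc(OCOC)c1[C@@H]1C[C@H](c2ccc(O)cc2)O[C@H](CCc2ccc(O)cc2)C1
F6 | step 7 | (2R)-1-[(2R,4S)-5-hydroxy-2-(4-hydroxyphenyl)-7-methoxy-3,4-dihydro-2H-chromen-4-yl]-4-(4-hydroxyphenyl)butan-2-ol | COc1cc(O)c2c(c1)O[C@@H](c1ccc(O)cc1)C[C@@H]2C[C@H](O)CCc1ccc(O)cc1
F7 | step 10 | 8-bromo derivative of 18 | COc1cc(O[Si](C(C)C)(C(C)C)C(C)C)c2c(c1Br)O[C@@H](c1ccc(O[Si](C(C)C)(C(C)C)C(C)C)cc1)C[C@@H]2C[C@H](O[Si](C(C)C)(C(C)C)C(C)C)CCc1ccc(O[Si](C(C)C)(C(C)C)C(C)C)cc1
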